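The six‑membered ring of colupone (C1 conjugated ketone, C2 carrying the isobutyryl group, C3 enol carbon, C4 and C6 the quaternary C(prenyl)2 carbons, C5 the ketone between them) is a cyclohexane‑1,3,5‑trione, formally a co‑trimer of ketenes, and its C3–C4 unit is diprenylketene in disguise. The plan closes the ring by a polyketide‑type chain extension and Claisen cyclisation in one operation: the sodium enolate of an open‑chain 3,5‑diketo ester (C5, C6, C1, C2 with the isobutyryl group) C‑acylates diprenylketene to form C2–C3, and the ketene‑derived enolate at C4 then attacks the ester to form C4–C5. Both partners come from methyl 2,2‑diprenylacetoacetate.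

Key step: step 5

Remark: prenyl stands for 3‑methylbut‑2‑en‑1‑yl. The target is achiral and is drawn as one enol tautomer of a 2‑acylcyclohexane‑1,3,5‑trione; the enol form delivered by the work‑up is taken as identical with it.

Step 1
Reactants: 1 methyl acetoacetate; 2 prenyl bromide
Product: 3 methyl 2,2‑diprenylacetoacetate
Conditions: NaH (2.3 equiv, two portions), 2 (2.3 equiv), THF, 0 °C to 25 °C
Reagents that add atoms: none
Why: Acetoacetic ester alkylation carried out twice: the sodium enolate of 1, and then that of the monoprenyl intermediate, displaces bromide from the primary allylic bromide by SN2 at carbon, which builds the quaternary carbon without creating a stereocentre.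

Step 2
Reactants: 3 methyl 2,2‑diprenylacetoacetate; 4 isobutyryl chloride
Product: 5 methyl 6‑methyl‑2,2‑diprenyl‑3,5‑dioxoheptanoate
Conditions: MgBr2·OEt2 (2.5 equiv), i‑Pr2NEt (3 equiv), CH2Cl2, 25 °C; cold dilute HCl work‑up
Reagents that add atoms: none
Why: Crossed Claisen‑type C‑acylation under soft enolisation: magnesium chelation of the β‑keto ester acidifies the acetyl methyl group, the only enolisable position because the α‑carbon is quaternary, so the amine forms the magnesium enolate, which is acylated at carbon by 4 and then held as the chelated diketonate against over‑acylation; no stereocentre is formed.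

Step 3
Reactants: 3 methyl 2,2‑diprenylacetoacetate
Product: 7 diprenylacetic acid, via methyl diprenylacetate 6 (not isolated)
Conditions: NaOMe (0.3 equiv), MeOH, 65 °C; then 4 M aq. NaOH, 65 °C; then 2 M HCl, 0 °C
Reagents that add atoms: sodium hydroxide, [Na+].[OH-]
Why: Retro‑Claisen cleavage of a non‑enolisable β‑keto ester (the acid cleavage of a disubstituted acetoacetate): methoxide adds to the acetyl carbonyl and expels the ester enolate of 6 together with methyl acetate, and saponification in the same pot gives 7, whose α‑carbon bears two identical prenyl groups and is no stereocentre.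

Step 4
Reactants: 7 diprenylacetic acid
Product: 8 diprenylacetyl chloride
Conditions: (COCl)2 (1.2 equiv), DMF (cat.), CH2Cl2, 0 °C to 25 °C; concentrated at once
Reagents that add atoms: oxalyl chloride, O=C(Cl)C(Cl)=O
Why: Acid chloride formation through the chloroiminium (Vilsmeier‑type) reagent from oxalyl chloride and DMF, run cold and concentrated at once so that the HCl released does not add to the trisubstituted alkenes.

Step 5
Reactants: 5 methyl 6‑methyl‑2,2‑diprenyl‑3,5‑dioxoheptanoate; 8 diprenylacetyl chloride
Product: 11 colupone, via diprenylketene 9 (not isolated), via triketo ester 10 (not isolated)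
Conditions: 8 (1.4 equiv), Et3N (1.5 equiv), THF, 25 °C, filtered under argon; filtrate added slowly to 5, NaH (3 equiv), THF, 0 °C to 25 °C; then cold 1 M HCl
Reagents that add atoms: none
Why: Et3N dehydrochlorinates 8 to ketene 9; the sodium diketonate of 5 adds through its central carbon (ring C2) to the sp carbon of 9 (ring C3) to give the tetrasubstituted enolate of 10, excess NaH removes the now strongly acidic tricarbonyl C2–H so that this enolate is not quenched, and its carbon (C4) attacks the methyl ester (C5) with loss of methoxide. The closest known reaction type is the alkoxide‑mediated cyclotrimerisation of dialkylketenes to hexaalkylcyclohexane‑1,3,5‑triones, in which an enolate C‑acylates a ketene and the new enolate closes by Dieckmann condensation onto an ester beside a quaternary carbon. The six‑membered ring closes by a 6‑(enolendo)‑exo‑trig Dieckmann condensation, favoured by the gem‑dialkyl effect of C6. No stereocentre arises because C4 and C6 each carry two identical prenyl groups. The step needs C‑ over O‑acylation, cross‑reaction over ketene self‑condensation and ring closure from C4 and not from the isopropyl methine of the side chain: O‑acylation is reversible because the enol ester enolate expels the diketonate again, slow addition keeps the ketene concentration low, and the enolate is created at C4 by the addition itself, so no deprotonation that could choose the other methine is needed.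

Compound list
1 | methyl acetoacetate (methyl 3‑oxobutanoate) | COC(=O)CC(C)=O | starting material
2 | prenyl bromide (1‑bromo‑3‑methylbut‑2‑ene) | CC(C)=CCBr | starting material
3 | methyl 2,2‑diprenylacetoacetate (methyl 2‑acetyl‑5‑methyl‑2‑(3‑methylbut‑2‑en‑1‑yl)hex‑4‑enoate) | COC(=O)C(CC=C(C)C)(CC=C(C)C)C(C)=O | intermediate
4 | isobutyryl chloride (2‑methylpropanoyl chloride) | CC(C)C(Cl)=O | starting material
5 | methyl 6‑methyl‑2,2‑bis(3‑methylbut‑2‑en‑1‑yl)‑3,5‑dioxoheptanoate | COC(=O)C(CC=C(C)C)(CC=C(C)C)C(=O)CC(=O)C(C)C | intermediate
6 | methyl diprenylacetate (methyl 5‑methyl‑2‑(3‑methylbut‑2‑en‑1‑yl)hex‑4‑enoate) | COC(=O)C(CC=C(C)C)CC=C(C)C | intermediate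
7 | diprenylacetic acid (5‑methyl‑2‑(3‑methylbut‑2‑en‑1‑yl)hex‑4‑enoic acid) | OC(=O)C(CC=C(C)C)CC=C(C)C | intermediate
8 | diprenylacetyl chloride (5‑methyl‑2‑(3‑methylbut‑2‑en‑1‑yl)hex‑4‑enoyl chloride) | ClC(=O)C(CC=C(C)C)CC=C(C)C | intermediate
9 | diprenylketene (5‑methyl‑2‑(3‑methylbut‑2‑en‑1‑yl)hexa‑1,4‑dien‑1‑one) | CC(C)=CCC(CC=C(C)C)=C=O | intermediate
10 | triketo ester, formed as its sodium enolate (methyl 9‑methyl‑2,2,6‑tris(3‑methylbut‑2‑en‑1‑yl)‑4‑(2‑methylpropanoyl)‑3,5‑dioxodec‑8‑enoate) | COC(=O)C(CC=C(C)C)(CC=C(C)C)C(=O)C(C(=O)C(C)C)C(=O)C(CC=C(C)C)CC=C(C)C | intermediate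
11 | colupone (3‑hydroxy‑2‑(2‑methylpropanoyl)‑4,4,6,6‑tetrakis(3‑methylbut‑2‑en‑1‑yl)cyclohex‑2‑ene‑1,5‑dione) | CC(C)=CCC1(CC=C(C)C)C(=O)C(C(=O)C(C)C)=C(O)C(CC=C(C)C)(CC=C(C)C)C1=O | target

Total step count: 5. Longest linear sequence: 4 steps (steps 1, 3, 4, 5).

Steps most likely to fail

Step 5. The ketene‑derived enolate may be protonated at C4 before it closes the ring. Re‑enolisation by the base would then favour the less hindered isopropyl methine and closure to an isomeric ring. O‑acylation and self‑condensation of the ketene may also consume material. The fallback abandons the ring construction and prenylates a preformed ring. It sets out from 4 and 2. Commercial phloroglucinol (Oc1cc(O)cc(O)c1) should undergo Friedel–Crafts acylation with 4 (AlCl3, nitrobenzene, 25 °C to 60 °C) to give 1‑(2,4,6‑trihydroxyphenyl)‑2‑methylpropan‑1‑one F1. Exhaustive C‑prenylation of F1 with excess 2 (NaOMe, MeOH, 0 °C) should then place two prenyl groups on each free ring carbon. This comes back to the route at 11, after separation from lower and O‑prenylated products.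

Step 2. The magnesium enolate may be acylated at oxygen or twice, or enolisation of the hindered ketone may stay incomplete. The fallback replaces acylation by aldol addition and oxidation. It sets out from 3. Kinetic deprotonation of the acetyl group (LiN(i‑Pr)2, THF, −78 °C) and addition to isobutyraldehyde (CC(C)C=O) should give racemic methyl 5‑hydroxy‑6‑methyl‑2,2‑bis(3‑methylbut‑2‑en‑1‑yl)‑3‑oxoheptanoate F2. Oxidation of the secondary alcohol with Dess–Martin periodinane (NaHCO3, CH2Cl2, 25 °C) should come back to the route at 5.

Step 3. If hydroxide acts before the retro‑Claisen cleavage is complete, the ester is saponified first and the β‑keto acid loses CO2 to a ketone (ketonic instead of acid cleavage). The fallback is a malonic ester synthesis. It sets out from 2. Double alkylation of dimethyl malonate (COC(=O)CC(=O)OC) with 2 (NaH, THF, 0 °C to 25 °C) should give dimethyl 2,2‑bis(3‑methylbut‑2‑en‑1‑yl)propanedioate F3. Saponification (KOH, aq. MeOH, 65 °C, then cold HCl) should give 2,2‑bis(3‑methylbut‑2‑en‑1‑yl)propanedioic acid F4. Thermal decarboxylation (neat, 150 °C) should come back to the route at 7.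

Further compounds
F1 | step 5 | 1‑(2,4,6‑trihydroxyphenyl)‑2‑methylpropan‑1‑one | CC(C)C(=O)c1c(O)cc(O)cc1O
F2 | step 2 | methyl 5‑hydroxy‑6‑methyl‑2,2‑bis(3‑methylbut‑2‑en‑1‑yl)‑3‑oxoheptanoate (racemic) | COC(=O)C(CC=C(C)C)(CC=C(C)C)C(=O)CC(O)C(C)C
F3 | step 3 | dimethyl 2,2‑bis(3‑methylbut‑2‑en‑1‑yl)propanedioate | COC(=O)C(CC=C(C)C)(CC=C(C)C)C(=O)OC
F4 | step 3 | 2,2‑bis(3‑methylbut‑2‑en‑1‑yl)propanedioic acid | OC(=O)C(CC=C(C)C)(CC=C(C)C)C(O)=O
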